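**Plan**

- Retrosynthesis cuts ring C of unit 1 (the eriodictyol half) at O1–C2 and C3–C4. Ring C is a phenol oxygen (O1) and a benzylic carbonyl carbon (C4) spanning a cis-1,2-diarylethane (C2 with ring B, C3 with C8'' of the naringenin half, unit 2). This is the adduct of an ortho-quinone methide (O1, C8a, C4a, C4) and a Z-stilbene, so one [4+2] step can build it.
- Forward order: the unit 2 flavanone is made first (chromone, then asymmetric aryl addition), iodinated at C8'', coupled to the ring B alkyne and semihydrogenated to the Z-stilbene. Ring C of unit 1 is then closed by cycloaddition with the quinone methide from a salicylaldehyde, C4 is oxidised to the ketone, and all protecting groups fall in one hydrogenolysis.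
- Stereochemistry: C2'' (R) comes from ligand control in a rhodium-catalysed conjugate addition. C2 and C3 become cis by suprafacial addition to the Z alkene, and their absolute sense (2R,3R in the target) is set by a chiral Brønsted acid. C3 cannot epimerise while C4 is an ether.
- Unit 2 carries benzyl carbonates instead of benzyl ethers on its phenols, so that its ring A is electron-poor and cannot steer the regiochemistry against ring B. They are cleaved together with the benzyl ethers at the end.

Key step: step 11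

Assumption: 18 is drawn with the 3,4-trans methyl ether expected next to the peri benzyloxy group (its C4 epimer serves equally, since C4 becomes a carbonyl), and the enantiomers of the ligand in step 3 and of the acid in step 11 are those that give the drawn configurations, to be confirmed on a first run.

**Step 1**
Reactants: 1 2,4,6-trihydroxyacetophenone
Product: 2 2-hydroxy-4,6-bis(benzyloxy)acetophenone
Conditions: BnBr (2.1 equiv), K2CO3, DMF, rt
Reagents that add atoms: benzyl bromide BrCc1ccccc1
Why: Williamson ether synthesis in which the hydroxyl hydrogen-bonded to the acetyl carbonyl stays free while the two others are alkylated, the usual selectivity for this acetophenone.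

**Step 2**
Reactants: 2 2-hydroxy-4,6-bis(benzyloxy)acetophenone
Product: 4 5,7-bis(benzyloxy)chromone, via enaminone 3 (not isolated)
Conditions: Me2NCH(OMe)2, toluene, 95 °C; then conc. HCl, CH2Cl2, rt
Reagents that add atoms: N,N-dimethylformamide dimethyl acetal COC(OC)N(C)C
Why: Enaminone chromone synthesis, in which the methyl ketone condenses with the amide acetal and acid then drives addition of the phenol and loss of dimethylamine to close the pyranone, both stages leaving benzyl ethers untouched.

**Step 3**
Reactants: 4 5,7-bis(benzyloxy)chromone; 5 4-(benzyloxy)phenylboronic acid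
Product: 6 (2R)-5,7-bis(benzyloxy)-2-[4-(benzyloxy)phenyl]chroman-4-one
Conditions: [Rh(OH)(cod)]2 (2.5 mol%), MeO-F12-BIPHEP [6,6'-dimethoxybiphenyl-2,2'-diylbis(bis(3,4,5-trifluorophenyl)phosphine), 6 mol%, enantiomer leading to 2R], toluene/H2O, 25 °C
Reagents that add atoms: none
Why: Rhodium-catalysed asymmetric 1,4-addition of an arylboronic acid to a chromone (Hayashi–Miyaura reaction), in which the aryl–rhodium species adds to C2 on the face left open by the chiral bisphosphine and so sets C2 as R, while the near-neutral medium limits ring opening to the chalcone.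

**Step 4**
Reactants: 6 (2R)-5,7-bis(benzyloxy)-2-[4-(benzyloxy)phenyl]chroman-4-one
Product: 7 (2R)-5,7-bis(benzyloxy)-2-[4-(benzyloxy)phenyl]-8-iodochroman-4-one
Conditions: NIS (1.05 equiv), DMF, rt, dark
Reagents that add atoms: N-iodosuccinimide O=C1CCC(=O)N1I
Why: Electrophilic aromatic iodination, which with O5 alkylated should go to C8 (flanked by the ring oxygen) in preference to C6 (between two benzyloxy groups) or the less activated 4-benzyloxyphenyl ring, under neutral conditions that do not touch C2.

**Step 5**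
Reactants: 7 (2R)-5,7-bis(benzyloxy)-2-[4-(benzyloxy)phenyl]-8-iodochroman-4-one
Product: 8 (2R)-5,7-dihydroxy-2-(4-hydroxyphenyl)-8-iodochroman-4-one
Conditions: BCl3 (6 equiv), C6HMe5 (9 equiv), CH2Cl2, −78 °C; then H2O
Reagents that add atoms: none
Why: Lewis acid debenzylation with BCl3 and pentamethylbenzene as a non-basic benzyl cation scavenger cleaves aryl benzyl ethers at low temperature while keeping the aryl iodide (which hydrogenolysis would remove) and avoiding base that could open the flavanone.

**Step 6**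
Reactants: 8 (2R)-5,7-dihydroxy-2-(4-hydroxyphenyl)-8-iodochroman-4-one
Product: 9 (2R)-5,7-bis(benzyloxycarbonyloxy)-2-[4-(benzyloxycarbonyloxy)phenyl]-8-iodochroman-4-one
Conditions: CbzCl (4 equiv), Et3N, DMAP (cat.), CH2Cl2, 0 °C to rt
Reagents that add atoms: benzyl chloroformate O=C(Cl)OCc1ccccc1
Why: Acylation of the three phenols gives aryl benzyl carbonates, electron-withdrawing groups that make ring A of unit 2 a poor cation-stabilising aryl for step 11 and that are later removed by hydrogenolysis.

**Step 7**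
Reactants: 10 3,4-bis(benzyloxy)benzaldehyde
Product: 11 1,2-bis(benzyloxy)-4-ethynylbenzene
Conditions: dimethyl (1-diazo-2-oxopropyl)phosphonate, K2CO3, MeOH/THF, 0 °C to rt
Reagents that add atoms: dimethyl (1-diazo-2-oxopropyl)phosphonate COP(=O)(OC)C(=[N+]=[N-])C(C)=O
Why: Seyferth–Gilbert homologation with the Ohira–Bestmann reagent converts the aldehyde into the terminal alkyne in one operation through a diazoalkene and 1,2-shift of the derived alkylidene carbene.

**Step 8**
Reactants: 9 (2R)-8-iodonaringenin tris(benzyl carbonate); 11 1,2-bis(benzyloxy)-4-ethynylbenzene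
Product: 12 (2R)-8-{[3,4-bis(benzyloxy)phenyl]ethynyl}-5,7-bis(benzyloxycarbonyloxy)-2-[4-(benzyloxycarbonyloxy)phenyl]chroman-4-one
Conditions: PdCl2(PPh3)2 (5 mol%), CuI (10 mol%), Et3N, THF, rt to 40 °C
Reagents that add atoms: none
Why: Sonogashira coupling, in which the acyloxy groups ease oxidative addition of zerovalent palladium into the hindered C–I bond, no free ortho phenol is present to cyclise to a benzofuran, and the tertiary amine is too weak to cleave the carbonates or open the flavanone.

**Step 9**
Reactants: 12 diarylalkyne of step 8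
Product: 13 (2R)-8-[(Z)-2-(3,4-bis(benzyloxy)phenyl)ethenyl]-5,7-bis(benzyloxycarbonyloxy)-2-[4-(benzyloxycarbonyloxy)phenyl]chroman-4-one
Conditions: H2 (1 atm), Pd/CaCO3 poisoned with Pb(OAc)2 (Lindlar catalyst), quinoline, EtOAc, rt
Reagents that add atoms: none
Why: Lindlar semihydrogenation delivers H2 syn to the alkyne on lead-poisoned palladium to give the Z alkene, and quinoline restrains over-reduction and hydrogenolysis of the benzyl ethers and benzyl carbonates.

**Step 10**
Reactants: 14 2,4,6-trihydroxybenzaldehyde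
Product: 15 2-hydroxy-4,6-bis(benzyloxy)benzaldehyde
Conditions: BnBr (2.05 equiv), K2CO3, DMF, 0 °C to rt
Reagents that add atoms: benzyl bromide BrCc1ccccc1
Why: Williamson ether synthesis with the same selectivity as in step 1, the hydroxyl chelated to the formyl group being the last to react.

**Step 11**
Reactants: 15 2-hydroxy-4,6-bis(benzyloxy)benzaldehyde; 13 Z-stilbene of step 9
Product: 18 (2R,3S,4S)-2,3-cis-3,4-trans-4-methoxyflavan carrying the unit 2 flavanone at C3, via dimethyl acetal 16 (not isolated), via methoxy ortho-quinone methide 17 (not isolated)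
Conditions: HC(OMe)3 (3 equiv), (R)-3,3'-bis(2,4,6-triisopropylphenyl)-1,1'-bi-2-naphthol N-triflylphosphoramide (10 mol%), 5 Å MS, toluene, −30 to 0 °C
Reagents that add atoms: trimethyl orthoformate COC(OC)OC
Why: Proposed new method: acid and orthoformate turn the aldehyde into acetal 16, which loses methanol to the O-methyl oxocarbenium ion/methoxy ortho-quinone methide 17, held as a hydrogen-bonded ion pair with the chiral phosphoramide anion; the Z-stilbene then adds in an asynchronous inverse-electron-demand hetero-Diels–Alder reaction in which C4–C3 bonding runs ahead and the phenol oxygen closes on C2. The closest known reactions are the acid-catalysed three-component union of salicylaldehydes, orthoformates and styrenes to 4-alkoxyflavans and the chiral N-triflylphosphoramide-catalysed [4+2] of ortho-quinone methides with styrenes, neither of which has been shown with a Z-stilbene or with chiral-anion control of an alkoxy-substituted quinone methide. Ring C of unit 1 closes by [4+2] cycloaddition (in the stepwise limit, by six-membered capture of the C2 benzylic cation by the phenol oxygen). C2 and C3 are set cis by suprafacial addition to the Z alkene and their absolute configuration by the alkene face the chiral counter-anion leaves open, while C4 follows the pseudoaxial preference of the methoxy group next to the peri benzyloxy group and is later erased. The step needs regioselectivity (C3, not C2, must bond to C4): the cation developing at C2 is stabilised by the para-benzyloxy group of ring B, whereas the aryl on C3 is twisted by two ortho oxygens and made electron-poor by its carbonates and ketone. It also needs ring closure to outrun C2–C3 rotation, which the intramolecular phenol and low temperature favour.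

**Step 12**
Reactants: 18 4-methoxyflavan of step 11
Product: 19 (2R,3R)-2,3-cis hepta-protected biflavanone (C4 ketone)
Conditions: DDQ (2 equiv), CH2Cl2/pH 7 phosphate buffer, 0 °C to rt
Reagents that add atoms: water O
Why: DDQ abstracts hydride from C4–H, activated by the methoxy group and the 5,7-dibenzyloxy ring A (the mode by which DDQ cleaves p-methoxybenzyl-type ethers and functionalises C4 of benzyl-protected flavans), and water converts the oxocarbenium ion through the hemiketal into the ketone, under cold buffered conditions chosen so that the now enolisable cis C3 is not epimerised.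

**Step 13**
Reactants: 19 protected biflavanone of step 12
Product: 20 (2R,3R)-2-(3,4-dihydroxyphenyl)-5,7-dihydroxy-3-[(2R)-5,7-dihydroxy-2-(4-hydroxyphenyl)-4-oxochroman-8-yl]chroman-4-one (target)
Conditions: H2 (1 atm), 10% Pd/C, EtOAc/MeOH, rt
Reagents that add atoms: none
Why: Catalytic hydrogenolysis cleaves the four benzyl ethers and the three benzyl carbonates (these with loss of toluene and CO2) under neutral conditions that should spare the ketones, the benzylic C2–O bonds of both flavanones and the base-sensitive cis C2/C3 relationship.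

**Compound list**

1 | 2,4,6-trihydroxyacetophenone | CC(=O)c1c(O)cc(O)cc1O | starting material
2 | 2-hydroxy-4,6-bis(benzyloxy)acetophenone | CC(=O)c1c(O)cc(OCc2ccccc2)cc1OCc1ccccc1 | intermediate
3 | (E)-3-(dimethylamino)-1-[2-hydroxy-4,6-bis(benzyloxy)phenyl]prop-2-en-1-one (enaminone, formed in the flask) | CN(C)/C=C/C(=O)c1c(O)cc(OCc2ccccc2)cc1OCc1ccccc1 | intermediate
4 | 5,7-bis(benzyloxy)-4H-chromen-4-one | O=c1ccoc2cc(OCc3ccccc3)cc(OCc3ccccc3)c12 | intermediate
5 | 4-(benzyloxy)phenylboronic acid | OB(O)c1ccc(OCc2ccccc2)cc1 | starting material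
6 | (2R)-5,7-bis(benzyloxy)-2-[4-(benzyloxy)phenyl]chroman-4-one | O=C1C[C@H](c2ccc(OCc3ccccc3)cc2)Oc2cc(OCc3ccccc3)cc(OCc3ccccc3)c12 | intermediate
7 | (2R)-5,7-bis(benzyloxy)-2-[4-(benzyloxy)phenyl]-8-iodochroman-4-one | O=C1C[C@H](c2ccc(OCc3ccccc3)cc2)Oc2c(I)c(OCc3ccccc3)cc(OCc3ccccc3)c12 | intermediate
8 | (2R)-5,7-dihydroxy-2-(4-hydroxyphenyl)-8-iodochroman-4-one | O=C1C[C@H](c2ccc(O)cc2)Oc2c(I)c(O)cc(O)c12 | intermediate
9 | (2R)-5,7-bis(benzyloxycarbonyloxy)-2-[4-(benzyloxycarbonyloxy)phenyl]-8-iodochroman-4-one | O=C1C[C@H](c2ccc(OC(=O)OCc3ccccc3)cc2)Oc2c(I)c(OC(=O)OCc3ccccc3)cc(OC(=O)OCc3ccccc3)c12 | intermediate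
10 | 3,4-bis(benzyloxy)benzaldehyde | O=Cc1ccc(OCc2ccccc2)c(OCc2ccccc2)c1 | starting material
11 | 1,2-bis(benzyloxy)-4-ethynylbenzene | C#Cc1ccc(OCc2ccccc2)c(OCc2ccccc2)c1 | intermediate
12 | (2R)-8-{[3,4-bis(benzyloxy)phenyl]ethynyl}-5,7-bis(benzyloxycarbonyloxy)-2-[4-(benzyloxycarbonyloxy)phenyl]chroman-4-one | O=C1C[C@H](c2ccc(OC(=O)OCc3ccccc3)cc2)Oc2c(C#Cc3ccc(OCc4ccccc4)c(OCc4ccccc4)c3)c(OC(=O)OCc3ccccc3)cc(OC(=O)OCc3ccccc3)c12 | intermediate
13 | (2R)-8-[(Z)-2-(3,4-bis(benzyloxy)phenyl)ethenyl]-5,7-bis(benzyloxycarbonyloxy)-2-[4-(benzyloxycarbonyloxy)phenyl]chroman-4-one | O=C1C[C@H](c2ccc(OC(=O)OCc3ccccc3)cc2)Oc2c(/C=C\c3ccc(OCc4ccccc4)c(OCc4ccccc4)c3)c(OC(=O)OCc3ccccc3)cc(OC(=O)OCc3ccccc3)c12 | intermediate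
14 | 2,4,6-trihydroxybenzaldehyde | O=Cc1c(O)cc(O)cc1O | starting material
15 | 2-hydroxy-4,6-bis(benzyloxy)benzaldehyde | O=Cc1c(O)cc(OCc2ccccc2)cc1OCc1ccccc1 | intermediate
16 | 2-(dimethoxymethyl)-3,5-bis(benzyloxy)phenol (dimethyl acetal, formed in the flask) | COC(OC)c1c(O)cc(OCc2ccccc2)cc1OCc1ccccc1 | intermediate
17 | 3,5-bis(benzyloxy)-6-(methoxymethylidene)cyclohexa-2,4-dien-1-one (methoxy ortho-quinone methide, formed in the flask; exocyclic alkene geometry not fixed, the rotamers interconvert through the oxocarbenium form) | COC=C1C(=O)C=C(OCc2ccccc2)C=C1OCc1ccccc1 | intermediate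
18 | (2R,3S,4S)-5,7-bis(benzyloxy)-2-[3,4-bis(benzyloxy)phenyl]-4-methoxy-3-{(2R)-5,7-bis(benzyloxycarbonyloxy)-2-[4-(benzyloxycarbonyloxy)phenyl]-4-oxochroman-8-yl}chromane (2,3-cis, 3,4-trans) | O=C1C[C@H](c2ccc(OC(=O)OCc3ccccc3)cc2)Oc2c1c(OC(=O)OCc3ccccc3)cc(OC(=O)OCc3ccccc3)c2[C@H]1[C@H](OC)c2c(OCc3ccccc3)cc(OCc3ccccc3)cc2O[C@H]1c1ccc(OCc2ccccc2)c(OCc2ccccc2)c1 | intermediate
19 | (2R,3R)-5,7-bis(benzyloxy)-2-[3,4-bis(benzyloxy)phenyl]-3-{(2R)-5,7-bis(benzyloxycarbonyloxy)-2-[4-(benzyloxycarbonyloxy)phenyl]-4-oxochroman-8-yl}chroman-4-one (2,3-cis) | O=C1C[C@H](c2ccc(OC(=O)OCc3ccccc3)cc2)Oc2c1c(OC(=O)OCc3ccccc3)cc(OC(=O)OCc3ccccc3)c2[C@H]1C(=O)c2c(OCc3ccccc3)cc(OCc3ccccc3)cc2O[C@H]1c1ccc(OCc2ccccc2)c(OCc2ccccc2)c1 | intermediate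
20 | (2R,3R)-2-(3,4-dihydroxyphenyl)-5,7-dihydroxy-3-[(2R)-5,7-dihydroxy-2-(4-hydroxyphenyl)-4-oxochroman-8-yl]chroman-4-one (2,3-cis; CNP0105436.4) | O=C1C[C@H](c2ccc(O)cc2)Oc2c1c(O)cc(O)c2[C@H]1C(=O)c2c(O)cc(O)cc2O[C@H]1c1ccc(O)c(O)c1 | target

**Step count and risks**

Total: 13 steps. Longest linear sequence: 11 steps (steps 1–6, 8, 9, 11, 12, 13).

Steps most likely to fail:

Step 11. The addition may run with the wrong regiochemistry or poor facial selectivity, the stabilised methoxy quinone methide may be too unreactive towards the hindered alkene, or the C4 ether may ionise again and lose the C3 proton. The fallback keeps the same two bonds and the same ring closure but uses known chemistry at a lower oxidation level. It sets out from 15 and 13. Reduction of 15 with NaBH4 gives 2-(hydroxymethyl)-3,5-bis(benzyloxy)phenol F1. Under acid catalysis (the same chiral N-triflylphosphoramide, a combination known for ortho-hydroxybenzyl alcohols and styrenes, or an achiral acid) F1 loses water to the unsubstituted, more electrophilic ortho-quinone methide. This adds to 13 to give the (2R,3R)-2,3-cis-flavan with a C4 methylene group F2. Because C2'' is fixed, the other cis adduct, the (2S,3S)-2,3-cis-flavan F3, is a diastereomer and would be removed by chromatography. DDQ in CH2Cl2/MeOH, the established C4 alkoxylation of benzyl-protected flavans, then installs the methoxy group and the route is rejoined at 18.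

Step 12. The oxocarbenium ion may lose the C3 proton, the new ketone may enolise with cis-to-trans epimerisation at C3, or hydride may be abstracted at C2 instead. The fallback replaces hydride abstraction by solvolysis and alcohol oxidation. It sets out from 18: exchange of the methyl ether in THF/H2O with pyridinium p-toluenesulfonate gives the (2R,3S)-2,3-cis-flavan-4-ol F4 (either C4 epimer serves). Dess–Martin periodinane buffered with NaHCO3 then gives the ketone, rejoining the route at 19.

Step 3. The electron-rich chromone may convert poorly, and enantiomeric purity may erode through reversible ring opening of the flavanone to the chalcone in the aqueous medium. The fallback builds the flavanone as a racemate and resolves it. It sets out from 2: Claisen–Schmidt condensation with commercial 4-(benzyloxy)benzaldehyde (KOH, EtOH) gives the chalcone (E)-1-[2-hydroxy-4,6-bis(benzyloxy)phenyl]-3-[4-(benzyloxy)phenyl]prop-2-en-1-one F5. Cyclisation with NaOAc in refluxing EtOH gives racemic 5,7-bis(benzyloxy)-2-[4-(benzyloxy)phenyl]chroman-4-one F6. Kinetic resolution by asymmetric transfer hydrogenation, with the enantiomer of RuCl(p-cymene)(TsDPEN) that reduces the 2S ketone and HCO2H/Et3N, converts the unwanted enantiomer into (2S,4S)-cis-5,7-bis(benzyloxy)-2-[4-(benzyloxy)phenyl]chroman-4-ol F7. The unreacted 2R ketone is recovered by chromatography, rejoining the route at 6.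

**Further compounds**

F1 | step 11 | 2-(hydroxymethyl)-3,5-bis(benzyloxy)phenol | OCc1c(O)cc(OCc2ccccc2)cc1OCc1ccccc1
F2 | step 11 | (2R,3R)-5,7-bis(benzyloxy)-2-[3,4-bis(benzyloxy)phenyl]-3-{(2R)-5,7-bis(benzyloxycarbonyloxy)-2-[4-(benzyloxycarbonyloxy)phenyl]-4-oxochroman-8-yl}chromane (2,3-cis, C4 methylene) | O=C1C[C@H](c2ccc(OC(=O)OCc3ccccc3)cc2)Oc2c1c(OC(=O)OCc3ccccc3)cc(OC(=O)OCc3ccccc3)c2[C@H]1Cc2c(OCc3ccccc3)cc(OCc3ccccc3)cc2O[C@H]1c1ccc(OCc2ccccc2)c(OCc2ccccc2)c1
F3 | step 11 | (2S,3S)-2,3-cis diastereomer of F2 (unit 2 unchanged, 2R) | O=C1C[C@H](c2ccc(OC(=O)OCc3ccccc3)cc2)Oc2c1c(OC(=O)OCc3ccccc3)cc(OC(=O)OCc3ccccc3)c2[C@@H]1Cc2c(OCc3ccccc3)cc(OCc3ccccc3)cc2O[C@@H]1c1ccc(OCc2ccccc2)c(OCc2ccccc2)c1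
F4 | step 12 | (2R,3S,4S)-5,7-bis(benzyloxy)-2-[3,4-bis(benzyloxy)phenyl]-3-{(2R)-5,7-bis(benzyloxycarbonyloxy)-2-[4-(benzyloxycarbonyloxy)phenyl]-4-oxochroman-8-yl}chroman-4-ol (2,3-cis, 3,4-trans drawn) | O=C1C[C@H](c2ccc(OC(=O)OCc3ccccc3)cc2)Oc2c1c(OC(=O)OCc3ccccc3)cc(OC(=O)OCc3ccccc3)c2[C@H]1[C@H](O)c2c(OCc3ccccc3)cc(OCc3ccccc3)cc2O[C@H]1c1ccc(OCc2ccccc2)c(OCc2ccccc2)c1
F5 | step 3 | (E)-1-[2-hydroxy-4,6-bis(benzyloxy)phenyl]-3-[4-(benzyloxy)phenyl]prop-2-en-1-one | O=C(/C=C/c1ccc(OCc2ccccc2)cc1)c1c(O)cc(OCc2ccccc2)cc1OCc1ccccc1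
F6 | step 3 | racemic 5,7-bis(benzyloxy)-2-[4-(benzyloxy)phenyl]chroman-4-one | O=C1CC(c2ccc(OCc3ccccc3)cc2)Oc2cc(OCc3ccccc3)cc(OCc3ccccc3)c12
F7 | step 3 | (2S,4S)-cis-5,7-bis(benzyloxy)-2-[4-(benzyloxy)phenyl]chroman-4-ol | O[C@H]1C[C@@H](c2ccc(OCc3ccccc3)cc2)Oc2cc(OCc3ccccc3)cc(OCc3ccccc3)c12
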